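Atom labels used throughout: decalin C1–C8a (ring B = C8a, C1–C4, C4a; ring A = C4a, C5–C8, C8a), with the methylidene groups on C2 and C7, the side chain on C3 and the gem-dimethyl group on C4. The 1,2-dioxane is O1′, O2′, C3′–C6′; the acid chain is C1″ (carboxyl) and C2″. These locants are also used in the compound names.

## Analysis of the target

Target 30 is a C24 peroxy acid built on a cis-fused decalin that carries exocyclic methylidene groups on C2 and C7, a gem-dimethyl group on C4 and, on C3, a CH2CH2 linker to the quaternary carbon C6′ of a 1,2-dioxane whose C3′ bears the propanoic acid carbon C2″. It has six stereocentres: C3 (R), C4a (S) and C8a (S) have their hydrogens on one face of ring B; in the dioxane the linker on C6′ (S) and the acid chain on C3′ (R) are trans and both equatorial, with the C6′ methyl axial; C2″ is R. The all-cis decalin is not the stable arrangement, because either chair–chair form has a syn-axial contact (C4 methyl against C8, or the C3 chain against C5). C8a therefore cannot be set by equilibration, and C3 must not be left to epimerise beside a C2 carbonyl once ring A is saturated. Two methylene groups separate the two stereo-clusters, so the decalin cannot steer the dioxane: C3′ and C2″ have to come from a chiral building block and C6′ from a relay inside the forming ring. The sensitive functions are the O–O bond (hydrogenation, low-valent metals, strong base at C3′–H), the β-peroxy acid (retro-oxa-Michael opening and C2″ epimerisation at the aldehyde stage) and the two 1,1-disubstituted alkenes (acid, electrophiles). The strategy rests on a hidden symmetry around C4: C4a carries C5–C6–C7(–C8) and C3 carries CH2–CH2–C6′(–C5′), both four-carbon chains oxidised at their third carbon, that is, two 3-oxobutyl groups on the carbons flanking the CMe2 unit of a dimedone-type 1,3-dione (C2, C1 and C8a are the dione carbons). If the two arms are cis the dione is meso, and closing ring A with one arm (bond C8–C8a) distinguishes C3 from C4a and fixes both configurations in one event.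

## Retrosynthetic reasoning

**30 ⇒ 28 ⇒ 27 (oxidation level of C1″).** The acid is taken back to primary alcohol 28 and its silyl ether 27. With C1″ at the alcohol level, C3′ is not β to a carbonyl, so substitution at C3′ does not compete with elimination and the peroxide cannot leave by retro-oxa-Michael. The forward oxidation has to stay neutral to weakly acidic.

**27 ⇒ 26 ⇒ 25 (bond O1′–C6′).** The quaternary peroxide carbon is the hardest centre of the side chain, so the ring is cut there. A hydroperoxide on C3′ that adds to an (E)-C5′=C6′ alkene through a chair, with an electrophile on C5′, turns alkene geometry into configuration at C6′: the substituent trans to C4′ becomes equatorial. The electrophile chosen is iodine (26), which is removed afterwards. The forward step must pick the trisubstituted alkene of 25, the only one with an internal nucleophile, over the two ring methylidene groups.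

**25 ⇒ 24 ⇒ 23 (bond C3′–O2′).** The secondary hydroperoxide is traced to carbinol 23 through mesylate 24, with inversion. The carbinol therefore has to be made with the opposite configuration at C3′.

**23 ⇒ 15 + 20 (bonds C4′–C5′ and C6′–CH3).** Cutting the allylic bond and the methyl branch together leads to terminal alkyne 15 and epoxide 20. Syn methyl-metalation of the alkyne gives only the E alkenyl metal, and opening of the epoxide at its CH2 brings in C4′, C3′ (with its oxygen), C2″ and C1″ without touching a stereocentre. A ketone olefination across C5′=C6′ was not chosen because it would not control the alkene geometry on which C6′ depends.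

**20 ⇒ 19 ⇒ 18 ⇒ 17 ⇒ 16.** C2″ is bought as Roche ester 16. One carbon is added to aldehyde 18 to give epoxide 19, and the oxirane centre is set by catalyst-controlled resolution, since the neighbouring methyl-bearing carbon controls it poorly.

**15 ⇒ 13 ⇒ 12 ⇒ 11 (alkyne and ring methylidenes).** The alkyne comes from methyl ketone 13; its methyl carbon becomes C5′. The two ring methylidene groups are placed early, at diketone 11, under non-basic conditions. From then on no carbonyl is left next to C3, and the strong bases and aluminium reagents of the side-chain work meet only hydrocarbon rings. The side-chain oxygen is kept as a carbinol (12) during this step.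

**11 ⇒ 10 ⇒ 9 (C8a–H and differentiation of three ketones).** C8a is set by adding hydrogen to the C8=C8a alkene of 10 from the face away from the axial C4 methyl. Before that, the side-chain ketone of 9 is reduced while the two ring carbonyls protect themselves as one delocalised dienolate. This is the only stage at which the three carbonyls differ in kind.

**9 ⇒ 7 (bond C8–C8a, ring A).** Enedione 9 is the aldol condensation product of meso tetraketone 7 through ketol 8. The cut is made here because it is the one bond whose formation breaks the mirror symmetry: a chiral acid that chooses one arm sets C3 and C4a at once and leaves the other arm as the first four carbons of the side chain.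

**7 ⇒ 6 ⇒ 5 ⇒ 4 ⇒ 3 ⇒ 1 + 2.** The arms are attached to C4 and C6 of dimedone 1 by two dianion alkylations with bromide 2. Alkylation is expected to give mainly the trans isomer of 4, and equilibration should also favour trans (allylic strain against the oxygen on C3 pushes the C4 arm axial). The cis relation is therefore set kinetically: vinylogous ester 5 is deprotonated at C6 and the enolate is protonated from the face away from the C4 arm to give 6, which is hydrolysed to 7.

## Alternatives that were turned down

**Alternative 1: anionic oxy-Cope rearrangement of a bridged bicyclic alkoxide.**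
- Disconnection and key step: the C4–C4a bond would be formed while a bridge bond is broken. A tertiary bicyclo[2.2.2]octenyl alkoxide (KH, 18-crown-6) would rearrange to cis-octalone A1.
- For: the cis ring fusion follows from the geometry of the [3,3] shift inside the bicycle and the quaternary C4 is made without an enolate alkylation. On C8a this is stronger than the facial hydrogenation used here.
- Against: A1 has no substituent on C3. The side chain would have to be put on a neopentyl α-carbon in the less stable configuration, against the competing C1 position. The absolute configuration needs a separate asymmetric cycloaddition, and C7 arrives as an allylic benzyl ether with a C5=C6 alkene that costs extra redox steps.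
- Comparison: the chosen plan has a weaker hold on C8a, but it delivers C3, C4a and four side-chain carbons from one symmetric precursor in a single catalytic step.

**Alternative 2: hydroboration and B-alkyl Suzuki closure of ring A.**
- Disconnection and key step: C7–C8. 9-BBN would add to a C8a=C8 methylidene and Pd(dppf)Cl2 would couple the C8 borane with a C7 vinyl bromide, giving A2.
- For: the bulky borane should read the axial C4 methyl better than H2 on a metal surface, and the C7 methylidene is formed in the coupling itself. On both points it is at least as strong as the chosen route.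
- Against: the cyclisation substrate is a fully substituted ring B with C2, C3 and C4a already set, which needs several independent asymmetric operations and uses no symmetry. C2 must still be oxidised and methylenated next to the epimerisable C3.
- Comparison: the chosen route reaches its key-step precursor in five steps from dimedone and offers an early, non-basic methylenation of C2 in exchange for a less secure C8a.

**Alternative 3: peroxide closure by mercuration as the central step.**
- Disconnection and key step: O1′–C6′. Hg(OAc)2 would activate the E trisubstituted alkene, the C3′ hydroperoxide would close the dioxane 6-endo and NaBH4 would replace mercury by hydrogen, giving A3.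
- For: divalent mercury is the best-precedented electrophile for hydroperoxides, and with C2 and C7 still ketones no other alkene competes. On chemoselectivity this is stronger than the iodonium closure used here.
- Against: borohydride meets two free ketones in A3. Both methylidene groups would have to be introduced after the peroxide, beside an epimerisable C3. The step does not address how the cis-decalin is obtained as one enantiomer.
- Comparison: the chosen route keeps the same geometric relay (E alkene to C6′) as an ordinary late step and spends its key step on the decalin, with the methylidene groups installed before the peroxide exists.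

Key step: step 6

Remark: the enantiomer written for the cobalt salen complex in step 15 is assumed to give the configuration shown; the mirror-image catalyst is used if a test run shows the opposite sense. In step 6, the phosphoric acid enantiomer that leads to the configuration shown is assigned by a test run.

## Route

Step 1
Reactants: 1 dimedone (5,5-dimethylcyclohexane-1,3-dione); 2 2-(2-bromoethyl)-2-methyl-1,3-dioxolane
Product: 3 (±)-5,5-dimethyl-4-[2-(2-methyl-1,3-dioxolan-2-yl)ethyl]cyclohexane-1,3-dione
Conditions: LiN(iPr)2 (2.2 equiv), THF/HMPA, −78 to 0 °C; 2, 0 °C to rt; pH 5 buffer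
Reagents that add atoms: none
Why: Dianion alkylation of a cyclic 1,3-dione: after the enol proton, the second equivalent of base removes a C4 proton and this carbanion, not the stabilised C2 position, attacks the primary bromide. HMPA raises the rate of substitution over elimination of 2.

Step 2
Reactants: 3 (±)-5,5-dimethyl-4-[2-(2-methyl-1,3-dioxolan-2-yl)ethyl]cyclohexane-1,3-dione; 2 2-(2-bromoethyl)-2-methyl-1,3-dioxolane
Product: 4 5,5-dimethyl-4,6-bis[2-(2-methyl-1,3-dioxolan-2-yl)ethyl]cyclohexane-1,3-dione (trans racemate and cis meso isomer)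
Conditions: LiN(iPr)2 (2.3 equiv), THF/HMPA, −78 to 0 °C; 2, 0 °C to rt; pH 5 buffer
Reagents that add atoms: none
Why: Second dianion alkylation: in the monoanion of 3 the C6 methylene is deprotonated in preference to the C4 methine, so the new arm enters at C6. The halide should approach anti to the C4 arm and give mainly the trans isomer; the ratio is irrelevant because step 4 passes through a planar C6.

Step 3
Reactants: 4 5,5-dimethyl-4,6-bis[2-(2-methyl-1,3-dioxolan-2-yl)ethyl]cyclohexane-1,3-dione
Product: 5 3-methoxy-5,5-dimethyl-4,6-bis[2-(2-methyl-1,3-dioxolan-2-yl)ethyl]cyclohex-2-en-1-one (cis and trans racemates)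
Conditions: Me3SiCHN2, MeOH/toluene, 0 °C to rt
Reagents that add atoms: trimethylsilyldiazomethane, C[Si](C)(C)C=[N+]=[N-]
Why: O-Methylation of the enolised dione by a diazoalkane gives the vinylogous ester under conditions that leave the ketals alone. The two oxygens are equivalent in each diastereomer, so one constitution results, with C6 as its only kinetically acidic position.

Step 4
Reactants: 5 3-methoxy-5,5-dimethyl-4,6-bis[2-(2-methyl-1,3-dioxolan-2-yl)ethyl]cyclohex-2-en-1-one
Product: 6 cis-(4R*,6S*)-3-methoxy-5,5-dimethyl-4,6-bis[2-(2-methyl-1,3-dioxolan-2-yl)ethyl]cyclohex-2-en-1-one (racemic)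
Conditions: LiN(iPr)2 (1.3 equiv), THF, −78 to −30 °C; inverse addition to AcOH/THF, −78 °C; NaHCO3
Reagents that add atoms: none
Why: Kinetic deprotonation at C6 (the alpha-prime position of the vinylogous ester) gives the same enolate from both diastereomers of 5. Kinetic protonation from the face away from the C4 arm, the bias that sends an alkyl halide trans, places the C6 arm cis to the C4 arm. Base equilibration is avoided because allylic strain against the C3 methoxy group should favour trans.

Step 5
Reactants: 6 cis-(4R*,6S*)-3-methoxy-5,5-dimethyl-4,6-bis[2-(2-methyl-1,3-dioxolan-2-yl)ethyl]cyclohex-2-en-1-one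
Product: 7 meso-(4R,6S)-5,5-dimethyl-4,6-bis(3-oxobutyl)cyclohexane-1,3-dione
Conditions: 1 M HCl, THF, rt
Reagents that add atoms: water, O
Why: Aqueous acid hydrolyses the vinylogous ester and both ketals. Both enantiomers of 6 give the same meso tetraketone, and at room temperature dilute acid should neither condense the arms with the enolised dione nor epimerise C4 or C6.

Step 6
Reactants: 7 meso-(4R,6S)-5,5-dimethyl-4,6-bis(3-oxobutyl)cyclohexane-1,3-dione
Product: 9 (3S,4aR)-4,4-dimethyl-3-(3-oxobutyl)-1,3,4,4a,5,6-hexahydronaphthalene-2,7-dione, via ketol 8 (not isolated)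
Conditions: TRIP [3,3′-bis(2,4,6-triisopropylphenyl)-1,1′-binaphthyl-2,2′-diyl hydrogen phosphate] (10 mol %; the enantiomer that gives 9), toluene, 50 °C, no drying agent
Reagents that add atoms: none
Why: Proposed new method: the phosphoric acid is expected to bind the enolised 1,3-dione and the enol of one side-chain methyl ketone through hydrogen bonds; that enol attacks the neighbouring ring carbonyl carbon (the future C8a) to give ketol 8, which loses water to the enone. The closest known reaction type is the Hajos–Parrish-type aldol condensation of 2,2-disubstituted 2-(3-oxobutyl)-1,3-diones catalysed by chiral phosphoric acids; new here are the enolisable dione and the choice between two arm/carbonyl pairs instead of two carbonyls. Ring A closes in a 6-(enolendo)-exo-trig mode. No stereocentre is created in the product, but C3 and C4a, mirror images of each other in 7, become different, and the chiral phosphate, by deciding which arm reacts, fixes the absolute configuration of both. The step needs enantiotopic-group selectivity and carbon over oxygen cyclisation. The substrate helps because each arm can reach only its own neighbouring carbonyl through a six-membered transition state. The bridged ketol from attack of the dione C2 on an arm ketone cannot dehydrate and reverts, and the cyclic enol ether from oxygen attack reopens with the water set free by the condensation.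

Step 7
Reactants: 9 (3S,4aR)-4,4-dimethyl-3-(3-oxobutyl)-1,3,4,4a,5,6-hexahydronaphthalene-2,7-dione
Product: 10 (3S,4aR)-3-(3-hydroxybutyl)-4,4-dimethyl-1,3,4,4a,5,6-hexahydronaphthalene-2,7-dione (both carbinol epimers)
Conditions: NaOH (1.1 equiv), NaBH4, EtOH/H2O, 0 °C; pH 6 phosphate buffer
Reagents that add atoms: none
Why: In base the two ring carbonyls form one delocalised dienolate (O–C2–C1–C8a–C8–C7–O) that is inert to borohydride, so only the side-chain ketone is reduced (in situ enolate protection). Neither C3–H nor C4a–H is acidic in this monoanion, and the carbinol configuration is irrelevant because it is oxidised again in step 10.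

Step 8
Reactants: 10 (3S,4aR)-3-(3-hydroxybutyl)-4,4-dimethyl-1,3,4,4a,5,6-hexahydronaphthalene-2,7-dione
Product: 11 (3S,4aS,8aS)-3-(3-hydroxybutyl)-4,4-dimethyl-cis-octahydronaphthalene-2,7(1H,3H)-dione (both carbinol epimers)
Conditions: H2 (1 atm), Pd/C (palladium on carbon), EtOAc, rt
Reagents that add atoms: none
Why: Heterogeneous hydrogenation of the enone alkene: ring B is held as a chair with C4a–H axial, so one C4 methyl is axial and covers the face of C8a on its side. Hydrogen should add from the other face and put C8a–H cis to C4a–H. After this step C4a and C8a can no longer epimerise.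

Step 9
Reactants: 11 (3S,4aS,8aS)-3-(3-hydroxybutyl)-4,4-dimethyl-cis-octahydronaphthalene-2,7(1H,3H)-dione
Product: 12 4-[(3R,4aS,8aS)-4,4-dimethyl-2,7-dimethylidene-cis-decahydronaphthalen-3-yl]butan-2-ol (both carbinol epimers)
Conditions: Zn, CH2Br2, TiCl4, THF/CH2Cl2, 0 °C to rt (excess reagent)
Reagents that add atoms: dibromomethane, BrCBr
Why: Lombardo methylenation is not basic, so both ring ketones, including the hindered C2 ketone, are converted without enolising C3, whose natural configuration is the less stable one in the saturated cis-decalone. The free hydroxyl only consumes reagent.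

Step 10
Reactants: 12 4-[(3R,4aS,8aS)-4,4-dimethyl-2,7-dimethylidene-cis-decahydronaphthalen-3-yl]butan-2-ol
Product: 13 4-[(3R,4aS,8aS)-4,4-dimethyl-2,7-dimethylidene-cis-decahydronaphthalen-3-yl]butan-2-one
Conditions: Dess–Martin periodinane, NaHCO3, CH2Cl2, rt
Reagents that add atoms: none
Why: Dess–Martin oxidation of the secondary alcohol; both epimers converge on one methyl ketone, which is now the only carbonyl group.

Step 11
Reactants: 13 4-[(3R,4aS,8aS)-4,4-dimethyl-2,7-dimethylidene-cis-decahydronaphthalen-3-yl]butan-2-one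
Product: 15 (3R,4aS,8aS)-3-(but-3-yn-1-yl)-4,4-dimethyl-2,7-dimethylidene-cis-decahydronaphthalene, via enol phosphate 14 (not isolated)
Conditions: LiN(iPr)2 (1.1 equiv), THF, −78 °C; ClP(O)(OEt)2; LiN(iPr)2 (2.3 equiv), −78 °C to rt
Reagents that add atoms: none
Why: Methyl ketone to terminal alkyne: kinetic deprotonation at the methyl group, O-phosphorylation and elimination of the enol phosphate with amide base. The former methyl carbon becomes C5′.

Step 12
Reactants: 16 methyl (S)-3-hydroxy-2-methylpropanoate (Roche ester)
Product: 17 methyl (S)-3-{[tert-butyl(dimethyl)silyl]oxy}-2-methylpropanoate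
Conditions: tert-butyldimethylsilyl chloride, imidazole, CH2Cl2, rt
Reagents that add atoms: tert-butyldimethylsilyl chloride, CC(C)(C)[Si](C)(C)Cl
Why: Silylation of the primary alcohol; the ether withstands the aluminium, lithium and aqueous base steps that follow and is removed by fluoride at the end.

Step 13
Reactants: 17 methyl (S)-3-{[tert-butyl(dimethyl)silyl]oxy}-2-methylpropanoate
Product: 18 (S)-3-{[tert-butyl(dimethyl)silyl]oxy}-2-methylpropanal
Conditions: (i-Bu)2AlH (1.05 equiv), CH2Cl2, −78 °C; aq. KNaC4H4O6 (potassium sodium tartrate)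
Reagents that add atoms: none
Why: Partial reduction of the ester stops at the aldehyde at low temperature; the aldehyde is used at once so that the alpha centre does not racemise.

Step 14
Reactants: 18 (S)-3-{[tert-butyl(dimethyl)silyl]oxy}-2-methylpropanal
Product: 19 tert-butyldimethyl{[(2S)-2-(oxiran-2-yl)propyl]oxy}silane (both oxirane epimers)
Conditions: trimethylsulfonium iodide, n-BuLi, THF, −10 to 0 °C
Reagents that add atoms: trimethylsulfonium iodide, C[S+](C)C.[I-]
Why: Corey–Chaykovsky methylene transfer from the sulfonium ylide to the aldehyde gives the terminal epoxide. Little control by the neighbouring centre is expected, so the epimer mixture is resolved in the next step.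

Step 15
Reactants: 19 tert-butyldimethyl{[(2S)-2-(oxiran-2-yl)propyl]oxy}silane (both oxirane epimers)
Product: 20 tert-butyldimethyl{[(2S)-2-[(2R)-oxiran-2-yl]propyl]oxy}silane
Conditions: (R,R)-(salen)Co(OAc) (trivalent cobalt; salen = N,N′-bis(3,5-di-tert-butylsalicylidene)cyclohexane-1,2-diamine dianion; 1 mol %), H2O (0.55 equiv), THF, 0 °C to rt
Reagents that add atoms: none
Why: Jacobsen hydrolytic kinetic resolution: the catalyst hydrolyses the terminal epoxide of one configuration to the diol and leaves the (R)-oxirane epimer. Catalyst control overrides the adjacent methyl-bearing centre.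

Step 16
Reactants: 15 (3R,4aS,8aS)-3-(but-3-yn-1-yl)-4,4-dimethyl-2,7-dimethylidene-cis-decahydronaphthalene; 20 tert-butyldimethyl{[(2S)-2-[(2R)-oxiran-2-yl]propyl]oxy}silane
Product: 23 (2S,3S,5E)-1-{[tert-butyl(dimethyl)silyl]oxy}-8-[(3R,4aS,8aS)-4,4-dimethyl-2,7-dimethylidene-cis-decahydronaphthalen-3-yl]-2,6-dimethyloct-5-en-3-ol, via alkenylalane 21 (not isolated), via lithium alanate 22 (not isolated)
Conditions: Me3Al (3 equiv), Cp2ZrCl2 (0.3 equiv), CH2Cl2, rt; volatiles removed; n-BuLi, THF/hexane, −78 °C; 20, −78 °C to rt; aq. KNaC4H4O6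
Reagents that add atoms: trimethylaluminium, C[Al](C)C
Why: Zirconium-catalysed methylalumination (Negishi) adds methyl and aluminium syn across the alkyne with methyl on the internal carbon, which gives the E alkenylalane only. Its butyl alanate opens the epoxide at CH2 with retention of the alkene geometry and of C3′. The 1,1-disubstituted ring alkenes are not carbometalated under these conditions.

Step 17
Reactants: 23 (2S,3S,5E)-1-{[tert-butyl(dimethyl)silyl]oxy}-8-[(3R,4aS,8aS)-4,4-dimethyl-2,7-dimethylidene-cis-decahydronaphthalen-3-yl]-2,6-dimethyloct-5-en-3-ol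
Product: 24 (2S,3S,5E)-1-{[tert-butyl(dimethyl)silyl]oxy}-8-[(3R,4aS,8aS)-4,4-dimethyl-2,7-dimethylidene-cis-decahydronaphthalen-3-yl]-2,6-dimethyloct-5-en-3-yl methanesulfonate
Conditions: methanesulfonyl chloride, Et3N, CH2Cl2, 0 °C
Reagents that add atoms: methanesulfonyl chloride, CS(=O)(=O)Cl
Why: Sulfonylation of the only free hydroxyl turns C3′ into an electrophile without touching its configuration.

Step 18
Reactants: 24 (2S,3S,5E)-1-{[tert-butyl(dimethyl)silyl]oxy}-8-[(3R,4aS,8aS)-4,4-dimethyl-2,7-dimethylidene-cis-decahydronaphthalen-3-yl]-2,6-dimethyloct-5-en-3-yl methanesulfonate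
Product: 25 tert-butyl({(2S,3R,5E)-8-[(3R,4aS,8aS)-4,4-dimethyl-2,7-dimethylidene-cis-decahydronaphthalen-3-yl]-3-hydroperoxy-2,6-dimethyloct-5-en-1-yl}oxy)dimethylsilane
Conditions: 50% aq. H2O2, KOH, MeOH/THF, 0 °C to rt
Reagents that add atoms: hydrogen peroxide, OO
Why: SN2 displacement of a secondary mesylate by hydroperoxide anion, a strong alpha-effect nucleophile, goes with inversion and gives C3′ in the configuration of the target. C1″ is at the alcohol level, so no carbonyl-assisted elimination is possible.

Step 19
Reactants: 25 tert-butyl({(2S,3R,5E)-8-[(3R,4aS,8aS)-4,4-dimethyl-2,7-dimethylidene-cis-decahydronaphthalen-3-yl]-3-hydroperoxy-2,6-dimethyloct-5-en-1-yl}oxy)dimethylsilane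
Product: 26 tert-butyl{(2S)-2-[(3R,5R,6S)-6-{2-[(3R,4aS,8aS)-4,4-dimethyl-2,7-dimethylidene-cis-decahydronaphthalen-3-yl]ethyl}-5-iodo-6-methyl-1,2-dioxan-3-yl]propoxy}dimethylsilane
Conditions: N-iodosuccinimide, NaHCO3, CH2Cl2, 0 °C, dark
Reagents that add atoms: N-iodosuccinimide, O=C1CCC(=O)N1I
Why: Cycloperoxyiodination: the iodonium ion on the trisubstituted alkene is opened by the terminal hydroperoxide oxygen at the tertiary carbon (6-endo, Markovnikov) through a chair with the C3′ substituent equatorial. Anti addition to the E alkene puts the linker equatorial and the methyl axial on C6′ (6′S). The ring methylidene groups can form iodonium ions only reversibly, since they have no internal nucleophile.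

Step 20
Reactants: 26 tert-butyl{(2S)-2-[(3R,5R,6S)-6-{2-[(3R,4aS,8aS)-4,4-dimethyl-2,7-dimethylidene-cis-decahydronaphthalen-3-yl]ethyl}-5-iodo-6-methyl-1,2-dioxan-3-yl]propoxy}dimethylsilane
Product: 27 tert-butyl{(2S)-2-[(3R,6S)-6-{2-[(3R,4aS,8aS)-4,4-dimethyl-2,7-dimethylidene-cis-decahydronaphthalen-3-yl]ethyl}-6-methyl-1,2-dioxan-3-yl]propoxy}dimethylsilane
Conditions: Bu3SnH (excess, concentrated), Et3B/air, toluene, 0 °C to rt
Reagents that add atoms: none
Why: Radical deiodination: iodine abstraction by the tin radical is far faster than its attack on the O–O bond. A high tin hydride concentration traps the C5′ radical before it can displace on the ring oxygen, a displacement that the ring geometry already disfavours.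

Step 21
Reactants: 27 tert-butyl{(2S)-2-[(3R,6S)-6-{2-[(3R,4aS,8aS)-4,4-dimethyl-2,7-dimethylidene-cis-decahydronaphthalen-3-yl]ethyl}-6-methyl-1,2-dioxan-3-yl]propoxy}dimethylsilane
Product: 28 (2S)-2-[(3R,6S)-6-{2-[(3R,4aS,8aS)-4,4-dimethyl-2,7-dimethylidene-cis-decahydronaphthalen-3-yl]ethyl}-6-methyl-1,2-dioxan-3-yl]propan-1-ol
Conditions: HF·pyridine, pyridine, THF, 0 °C to rt
Reagents that add atoms: none
Why: Buffered fluoride cleaves the primary silyl ether without the basic conditions that could fragment a secondary peroxide; the buffer keeps the exocyclic alkenes from isomerising.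

Step 22
Reactants: 28 (2S)-2-[(3R,6S)-6-{2-[(3R,4aS,8aS)-4,4-dimethyl-2,7-dimethylidene-cis-decahydronaphthalen-3-yl]ethyl}-6-methyl-1,2-dioxan-3-yl]propan-1-ol
Product: 30 (2R)-2-[(3R,6S)-6-{2-[(3R,4aS,8aS)-4,4-dimethyl-2,7-dimethylidene-cis-decahydronaphthalen-3-yl]ethyl}-6-methyl-1,2-dioxan-3-yl]propanoic acid (CNP0363961.1), via aldehyde 29 (not isolated)
Conditions: Dess–Martin periodinane, NaHCO3, CH2Cl2, 0 °C; then NaClO2, NaH2PO4, 2-methylbut-2-ene (large excess), t-BuOH/H2O, 0 °C
Reagents that add atoms: sodium chlorite, [Na+].[O-]Cl=O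
Why: Dess–Martin then Pinnick oxidation keeps the medium neutral to weakly acidic, so the β-peroxy aldehyde neither epimerises at C2″ nor expels the peroxide by retro-oxa-Michael reaction. The alkene scavenger takes up hypochlorous acid before it reaches the ring methylidene groups.

## Compound list

1 | dimedone (5,5-dimethylcyclohexane-1,3-dione) | CC1(C)CC(=O)CC(=O)C1 | starting material
2 | 2-(2-bromoethyl)-2-methyl-1,3-dioxolane | CC1(CCBr)OCCO1 | starting material
3 | (±)-5,5-dimethyl-4-[2-(2-methyl-1,3-dioxolan-2-yl)ethyl]cyclohexane-1,3-dione (racemic) | CC1(CCC2C(=O)CC(=O)CC2(C)C)OCCO1 | intermediate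
4 | 5,5-dimethyl-4,6-bis[2-(2-methyl-1,3-dioxolan-2-yl)ethyl]cyclohexane-1,3-dione (trans racemate and cis meso isomer) | CC1(CCC2C(=O)CC(=O)C(CCC3(C)OCCO3)C2(C)C)OCCO1 | intermediate
5 | 3-methoxy-5,5-dimethyl-4,6-bis[2-(2-methyl-1,3-dioxolan-2-yl)ethyl]cyclohex-2-en-1-one (cis and trans racemates) | COC1=CC(=O)C(CCC2(C)OCCO2)C(C)(C)C1CCC1(C)OCCO1 | intermediate
6 | cis-(4R*,6S*)-3-methoxy-5,5-dimethyl-4,6-bis[2-(2-methyl-1,3-dioxolan-2-yl)ethyl]cyclohex-2-en-1-one (racemic, one enantiomer drawn) | CC1(OCCO1)CC[C@H]1C(OC)=CC(=O)[C@@H](CCC2(C)OCCO2)C1(C)C | intermediate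
7 | meso-(4R,6S)-5,5-dimethyl-4,6-bis(3-oxobutyl)cyclohexane-1,3-dione | CC(=O)CC[C@H]1C(=O)CC(=O)[C@@H](CCC(C)=O)C1(C)C | intermediate
8 | ketol: (3S,4aR)-8a-hydroxy-4,4-dimethyl-3-(3-oxobutyl)octahydronaphthalene-2,7-dione (C8a configuration not defined) | O=C1CC[C@H]2C(O)(C1)CC(=O)[C@@H](CCC(C)=O)C2(C)C | intermediate (not isolated)
9 | (3S,4aR)-4,4-dimethyl-3-(3-oxobutyl)-1,3,4,4a,5,6-hexahydronaphthalene-2,7-dione | O=C1CC[C@H]2C(=C1)CC(=O)[C@@H](CCC(C)=O)C2(C)C | intermediate
10 | (3S,4aR)-3-(3-hydroxybutyl)-4,4-dimethyl-1,3,4,4a,5,6-hexahydronaphthalene-2,7-dione (both carbinol epimers) | O=C1CC[C@H]2C(=C1)CC(=O)[C@@H](CCC(C)O)C2(C)C | intermediate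
11 | (3S,4aS,8aS)-3-(3-hydroxybutyl)-4,4-dimethyl-cis-octahydronaphthalene-2,7(1H,3H)-dione (both carbinol epimers) | O=C1CC[C@H]2[C@@H](C1)CC(=O)[C@@H](CCC(C)O)C2(C)C | intermediate
12 | 4-[(3R,4aS,8aS)-4,4-dimethyl-2,7-dimethylidene-cis-decahydronaphthalen-3-yl]butan-2-ol (both carbinol epimers) | C=C1CC[C@H]2[C@@H](C1)CC(=C)[C@@H](CCC(C)O)C2(C)C | intermediate
13 | 4-[(3R,4aS,8aS)-4,4-dimethyl-2,7-dimethylidene-cis-decahydronaphthalen-3-yl]butan-2-one | C=C1CC[C@H]2[C@@H](C1)CC(=C)[C@@H](CCC(C)=O)C2(C)C | intermediate
14 | 4-[(3R,4aS,8aS)-4,4-dimethyl-2,7-dimethylidene-cis-decahydronaphthalen-3-yl]but-1-en-2-yl diethyl phosphate | C=C1CC[C@H]2[C@@H](C1)CC(=C)[C@@H](CCC(=C)OP(=O)(OCC)OCC)C2(C)C | intermediate (not isolated)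
15 | (3R,4aS,8aS)-3-(but-3-yn-1-yl)-4,4-dimethyl-2,7-dimethylidene-cis-decahydronaphthalene | C=C1CC[C@H]2[C@@H](C1)CC(=C)[C@@H](CCC#C)C2(C)C | intermediate
16 | methyl (S)-3-hydroxy-2-methylpropanoate | COC(=O)[C@@H](C)CO | starting material
17 | methyl (S)-3-{[tert-butyl(dimethyl)silyl]oxy}-2-methylpropanoate | COC(=O)[C@@H](C)CO[Si](C)(C)C(C)(C)C | intermediate
18 | (S)-3-{[tert-butyl(dimethyl)silyl]oxy}-2-methylpropanal | O=C[C@@H](C)CO[Si](C)(C)C(C)(C)C | intermediate
19 | tert-butyldimethyl{[(2S)-2-(oxiran-2-yl)propyl]oxy}silane (both oxirane epimers) | C1OC1[C@@H](C)CO[Si](C)(C)C(C)(C)C | intermediate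
20 | tert-butyldimethyl{[(2S)-2-[(2R)-oxiran-2-yl]propyl]oxy}silane | C1[C@@H]([C@@H](C)CO[Si](C)(C)C(C)(C)C)O1 | intermediate
21 | [(1E)-4-[(3R,4aS,8aS)-4,4-dimethyl-2,7-dimethylidene-cis-decahydronaphthalen-3-yl]-2-methylbut-1-en-1-yl]dimethylalane | C=C1CC[C@H]2[C@@H](C1)CC(=C)[C@@H](CC/C(C)=C/[Al](C)C)C2(C)C | intermediate (not isolated)
22 | lithium butyl[(1E)-4-[(3R,4aS,8aS)-4,4-dimethyl-2,7-dimethylidene-cis-decahydronaphthalen-3-yl]-2-methylbut-1-en-1-yl]dimethylalanate | [Li+].C=C1CC[C@H]2[C@@H](C1)CC(=C)[C@@H](CC/C(C)=C/[Al-](C)(C)CCCC)C2(C)C | intermediate (not isolated)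
23 | (2S,3S,5E)-1-{[tert-butyl(dimethyl)silyl]oxy}-8-[(3R,4aS,8aS)-4,4-dimethyl-2,7-dimethylidene-cis-decahydronaphthalen-3-yl]-2,6-dimethyloct-5-en-3-ol | C=C1CC[C@H]2[C@@H](C1)CC(=C)[C@@H](CC/C(C)=C/C[C@@H]([C@@H](C)CO[Si](C)(C)C(C)(C)C)O)C2(C)C | intermediate
24 | (2S,3S,5E)-1-{[tert-butyl(dimethyl)silyl]oxy}-8-[(3R,4aS,8aS)-4,4-dimethyl-2,7-dimethylidene-cis-decahydronaphthalen-3-yl]-2,6-dimethyloct-5-en-3-yl methanesulfonate | C=C1CC[C@H]2[C@@H](C1)CC(=C)[C@@H](CC/C(C)=C/C[C@@H]([C@@H](C)CO[Si](C)(C)C(C)(C)C)OS(C)(=O)=O)C2(C)C | intermediate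
25 | tert-butyl({(2S,3R,5E)-8-[(3R,4aS,8aS)-4,4-dimethyl-2,7-dimethylidene-cis-decahydronaphthalen-3-yl]-3-hydroperoxy-2,6-dimethyloct-5-en-1-yl}oxy)dimethylsilane | C=C1CC[C@H]2[C@@H](C1)CC(=C)[C@@H](CC/C(C)=C/C[C@H]([C@@H](C)CO[Si](C)(C)C(C)(C)C)OO)C2(C)C | intermediate
26 | tert-butyl{(2S)-2-[(3R,5R,6S)-6-{2-[(3R,4aS,8aS)-4,4-dimethyl-2,7-dimethylidene-cis-decahydronaphthalen-3-yl]ethyl}-5-iodo-6-methyl-1,2-dioxan-3-yl]propoxy}dimethylsilane | C=C1CC[C@H]2[C@@H](C1)CC(=C)[C@@H](CC[C@@]1(C)[C@H](I)C[C@H]([C@@H](C)CO[Si](C)(C)C(C)(C)C)OO1)C2(C)C | intermediate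
27 | tert-butyl{(2S)-2-[(3R,6S)-6-{2-[(3R,4aS,8aS)-4,4-dimethyl-2,7-dimethylidene-cis-decahydronaphthalen-3-yl]ethyl}-6-methyl-1,2-dioxan-3-yl]propoxy}dimethylsilane | C=C1CC[C@H]2[C@@H](C1)CC(=C)[C@@H](CC[C@@]1(C)CC[C@H]([C@@H](C)CO[Si](C)(C)C(C)(C)C)OO1)C2(C)C | intermediate
28 | (2S)-2-[(3R,6S)-6-{2-[(3R,4aS,8aS)-4,4-dimethyl-2,7-dimethylidene-cis-decahydronaphthalen-3-yl]ethyl}-6-methyl-1,2-dioxan-3-yl]propan-1-ol | C=C1CC[C@H]2[C@@H](C1)CC(=C)[C@@H](CC[C@@]1(C)CC[C@H]([C@@H](C)CO)OO1)C2(C)C | intermediate
29 | (2R)-2-[(3R,6S)-6-{2-[(3R,4aS,8aS)-4,4-dimethyl-2,7-dimethylidene-cis-decahydronaphthalen-3-yl]ethyl}-6-methyl-1,2-dioxan-3-yl]propanal | C=C1CC[C@H]2[C@@H](C1)CC(=C)[C@@H](CC[C@@]1(C)CC[C@H]([C@@H](C)C=O)OO1)C2(C)C | intermediate (not isolated)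
30 | (2R)-2-[(3R,6S)-6-{2-[(3R,4aS,8aS)-4,4-dimethyl-2,7-dimethylidene-cis-decahydronaphthalen-3-yl]ethyl}-6-methyl-1,2-dioxan-3-yl]propanoic acid (CNP0363961.1) | C=C1CC[C@H]2[C@@H](C1)CC(=C)[C@@H](CC[C@@]1(C)CC[C@H]([C@@H](C)C(=O)O)OO1)C2(C)C | target

## Step count and least certain steps

Total: 22 steps. Longest linear sequence: 18 steps from dimedone (steps 1–11 and 16–22). The epoxide branch (steps 12–15) is 4 steps from the Roche ester.

**Step 6 (key step).**
- Risk: the enolised dione is a poor electrophile. Carbon–carbon bond formation may lose to oxygen cyclisation (the enol oxygen adding to the arm ketone) or be held up in the bridged ketol. The catalyst may discriminate the two arms poorly, and acid-mediated epimerisation at the carbons flanking CMe2, before or after ring closure, would erode the enantiomeric purity.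
- Fallback (known chemistry): from 7, the same ring is closed without asymmetric induction by a classical amine-mediated aldol cyclodehydration (pyrrolidine, AcOH, toluene, warm), which gives 9 together with its mirror image, ent-9 F1. The enantiomers are separated by preparative chromatography on a chiral stationary phase, and the route is rejoined at 9.

**Step 18.**
- Risk: substitution at C3′ is slow because of the branch at C2″, and hydroxide or hydroperoxide anion can instead remove a C4′ proton, with elimination towards the alkene.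
- Fallback: from 23, the alcohol is converted into its 2-nitrobenzenesulfonate F2 (2-nitrobenzenesulfonyl chloride, Et3N, DMAP). This is displaced with inversion by the caesium salt of a protected hydroperoxide (2-methoxypropan-2-yl hydroperoxide, CsOH, DMF, 0 °C), a less basic nucleophile in a dipolar solvent, to give peroxyketal F3. Aqueous acetic acid releases hydroperoxide 25, where the route is rejoined.

**Step 19 (with step 20).**
- Risk: the iodonium source may be consumed by the two ring methylidene groups or oxidise the hydroperoxide, the ring may close 5-exo, and the later radical deiodination may break the O–O bond.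
- Fallback: the closure is moved to a stage without ring alkenes. From 11, both ring ketones are turned into latent methylidene groups by addition of Me3SiCH2Li/CeCl3, giving bis(β-hydroxysilane) F4.
- The chemistry of steps 10, 11, 16, 17 and 18 is then repeated with extra base and Me3Al for the two tertiary hydroxyls. This gives ketone F5, alkyne F6, homoallylic alcohol F7, mesylate F8 and hydroperoxide F9.
- Cycloperoxymercuration with Hg(OAc)2 in CH2Cl2 and demercuration with NaBH4/NaOH gives dioxane F10. HF·pyridine then brings about both Peterson eliminations and removes the silyl ether, and the route is rejoined at 28.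

**Step 4.**
- Risk: incomplete deprotonation of the hindered C6 methine or poor facial discrimination in the protonation would leave trans isomer, which carries racemic material into the key step.
- Fallback: the C6 centre is set by hydrogen delivery instead. From 3, the dianion is added to (2-methyl-1,3-dioxolan-2-yl)acetaldehyde to give aldol F11. Dehydration through the mesylate (methanesulfonyl chloride, Et3N; DBU) gives the C6 alkylidene dione F12. Hydrogenation over Pd/C, expected on the face away from the C4 arm, gives the cis bis-ketal dione F13. Hydrolysis as in step 5 returns to the route at 7.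

**Step 8.**
- Risk: poor facial selectivity. Addition of hydrogen on the face of the axial methyl would give the more stable trans-decalin, which cannot be corrected later.
- Fallback: from 10, substrate control is replaced by catalyst control. Homogeneous hydrogenation with a chiral iridium phosphinooxazoline complex, [Ir(cod)(PHOX)][B(C6H3(CF3)2)4], is tried with each ligand enantiomer and the matched one is used. No new compound is involved and the route continues at 11.

## Further compounds

F1 | step 6 | (3R,4aS)-4,4-dimethyl-3-(3-oxobutyl)-1,3,4,4a,5,6-hexahydronaphthalene-2,7-dione (ent-9) | O=C1CC[C@@H]2C(=C1)CC(=O)[C@H](CCC(C)=O)C2(C)C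
F2 | step 18 | (2S,3S,5E)-1-{[tert-butyl(dimethyl)silyl]oxy}-8-[(3R,4aS,8aS)-4,4-dimethyl-2,7-dimethylidene-cis-decahydronaphthalen-3-yl]-2,6-dimethyloct-5-en-3-yl 2-nitrobenzenesulfonate | C=C1CC[C@H]2[C@@H](C1)CC(=C)[C@@H](CC/C(C)=C/C[C@@H]([C@@H](C)CO[Si](C)(C)C(C)(C)C)OS(=O)(=O)c1ccccc1[N+](=O)[O-])C2(C)C
F3 | step 18 | tert-butyl({(2S,3R,5E)-8-[(3R,4aS,8aS)-4,4-dimethyl-2,7-dimethylidene-cis-decahydronaphthalen-3-yl]-3-[(2-methoxypropan-2-yl)peroxy]-2,6-dimethyloct-5-en-1-yl}oxy)dimethylsilane | C=C1CC[C@H]2[C@@H](C1)CC(=C)[C@@H](CC/C(C)=C/C[C@H]([C@@H](C)CO[Si](C)(C)C(C)(C)C)OOC(C)(C)OC)C2(C)C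
F4 | step 19 | (3S,4aS,8aS)-3-(3-hydroxybutyl)-4,4-dimethyl-2,7-bis[(trimethylsilyl)methyl]-cis-decahydronaphthalene-2,7-diol (carbinol epimers) | C[Si](C)(C)CC1(O)CC[C@H]2[C@@H](C1)CC(O)(C[Si](C)(C)C)[C@@H](CCC(C)O)C2(C)C
F5 | step 19 | 4-{(3S,4aS,8aS)-2,7-dihydroxy-4,4-dimethyl-2,7-bis[(trimethylsilyl)methyl]-cis-decahydronaphthalen-3-yl}butan-2-one | C[Si](C)(C)CC1(O)CC[C@H]2[C@@H](C1)CC(O)(C[Si](C)(C)C)[C@@H](CCC(C)=O)C2(C)C
F6 | step 19 | (3S,4aS,8aS)-3-(but-3-yn-1-yl)-4,4-dimethyl-2,7-bis[(trimethylsilyl)methyl]-cis-decahydronaphthalene-2,7-diol | C[Si](C)(C)CC1(O)CC[C@H]2[C@@H](C1)CC(O)(C[Si](C)(C)C)[C@@H](CCC#C)C2(C)C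
F7 | step 19 | (3S,4aS,8aS)-3-[(3E,6S,7S)-8-{[tert-butyl(dimethyl)silyl]oxy}-6-hydroxy-3,7-dimethyloct-3-en-1-yl]-4,4-dimethyl-2,7-bis[(trimethylsilyl)methyl]-cis-decahydronaphthalene-2,7-diol | C[Si](C)(C)CC1(O)CC[C@H]2[C@@H](C1)CC(O)(C[Si](C)(C)C)[C@@H](CC/C(C)=C/C[C@@H]([C@@H](C)CO[Si](C)(C)C(C)(C)C)O)C2(C)C
F8 | step 19 | C3′ methanesulfonate of F7 | C[Si](C)(C)CC1(O)CC[C@H]2[C@@H](C1)CC(O)(C[Si](C)(C)C)[C@@H](CC/C(C)=C/C[C@@H]([C@@H](C)CO[Si](C)(C)C(C)(C)C)OS(C)(=O)=O)C2(C)C
F9 | step 19 | C3′ hydroperoxide (inverted) corresponding to F8 | C[Si](C)(C)CC1(O)CC[C@H]2[C@@H](C1)CC(O)(C[Si](C)(C)C)[C@@H](CC/C(C)=C/C[C@H]([C@@H](C)CO[Si](C)(C)C(C)(C)C)OO)C2(C)C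
F10 | step 19 | (3S,4aS,8aS)-3-{2-[(3S,6R)-6-[(2S)-1-{[tert-butyl(dimethyl)silyl]oxy}propan-2-yl]-3-methyl-1,2-dioxan-3-yl]ethyl}-4,4-dimethyl-2,7-bis[(trimethylsilyl)methyl]-cis-decahydronaphthalene-2,7-diol | C[Si](C)(C)CC1(O)CC[C@H]2[C@@H](C1)CC(O)(C[Si](C)(C)C)[C@@H](CC[C@@]1(C)CC[C@H]([C@@H](C)CO[Si](C)(C)C(C)(C)C)OO1)C2(C)C
F11 | step 4 | 4-[1-hydroxy-2-(2-methyl-1,3-dioxolan-2-yl)ethyl]-5,5-dimethyl-6-[2-(2-methyl-1,3-dioxolan-2-yl)ethyl]cyclohexane-1,3-dione | CC1(CCC2C(=O)CC(=O)C(C(O)CC3(C)OCCO3)C2(C)C)OCCO1
F12 | step 4 | 5,5-dimethyl-6-[2-(2-methyl-1,3-dioxolan-2-yl)ethyl]-4-[2-(2-methyl-1,3-dioxolan-2-yl)ethylidene]cyclohexane-1,3-dione | CC1(CCC2C(=O)CC(=O)C(=CCC3(C)OCCO3)C2(C)C)OCCO1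
F13 | step 4 | meso-(4R,6S)-5,5-dimethyl-4,6-bis[2-(2-methyl-1,3-dioxolan-2-yl)ethyl]cyclohexane-1,3-dione | CC1(OCCO1)CC[C@H]1C(=O)CC(=O)[C@@H](CCC2(C)OCCO2)C1(C)C
F0 | step 8 | none | none
A1 | alternative 1 | cis-fused 7-(benzyloxy)-4,4-dimethyl-3,4,4a,7,8,8a-hexahydronaphthalen-2(1H)-one | C(c1ccccc1)O[C@H]1C=C[C@H]2[C@@H](C1)CC(=O)CC2(C)C
A2 | alternative 2 | tert-butyldimethylsilyl ether of the cis-decalin-2-ol with C7 methylidene, C4 gem-dimethyl and a 2-(2-methyl-1,3-dioxolan-2-yl)ethyl chain on C3 | C=C1CC[C@H]2[C@@H](C1)C[C@H](O[Si](C)(C)C(C)(C)C)[C@@H](CCC1(C)OCCO1)C2(C)C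
A3 | alternative 3 | silyl-protected 1,2-dioxane alcohol on the cis-decalin-2,7-dione | O=C1CC[C@H]2[C@@H](C1)CC(=O)[C@@H](CC[C@@]1(C)CC[C@H]([C@@H](C)CO[Si](C)(C)C(C)(C)C)OO1)C2(C)C
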